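At late times a reversible L ⇌ Z stops moving, and the share cL/(cL+cZ) stands at an end share given by the stopping ratio cZ/cL. A ratio of 1 is the symmetric zero of my scale, an even split.

| setting | Sunday's | Friday's | red | blue | grey | teal |
|---|---|---|---|---|---|---|
| G | 0.036 M | 0.054 M | 0.072 M | 0.072 M | 0.072 M | 0.072 M |
| E | 1.1 mol% | 1.1 mol% | 1.1 mol% | 1.1 mol% | 1.1 mol% | 1.1 mol% |
| temperature | 50 °C | 83 °C | 35 °C | 95 °C | 55 °C | 75 °C |
| remark | run made earlier | run made earlier |  |  |  |  |
| time |  |  | 80 min | 80 min | 80 min | 80 min |

- Sunday's (time / min: L / %, Z / %): 2.00: 4.1, 0; 3.00: 6.0, 0.1; 5.00: 10.6, 0.3; 10.0: 17.5, 1.4; 15.0: 23.3, 1.8; 25.0: 29.7, 8.3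
- Friday's (time / min: L / %, Z / %): 0.250: 11.6, 1.4; 1.00: 27.9, 10.3; 1.33: 30.7, 16.4; 2.50: 32.2, 31.5; 4.00: 29.6, 46.4; 5.00: 27.8, 52.6

(each reading ± 0.5 percentage points)

- steps that have been proposed: L <-> Z; G <-> L; 2 E <-> Q

1. which flask leads in share of L in all that became L or Z ("all alike" within 1.5 percentage points) (red / blue / grey / teal / all alike)
2. share of L in all that became L or Z, red
3. share of L in all that became L or Z, blue
4. share of L in all that became L or Z, grey
5. share of L in all that became L or Z, teal

1. Time. In Friday's run cL stays near 30.0% from 1.00 min to 5.00 min, but the growth of cZ slows from 0.141 min⁻¹ to 0.0844 min⁻¹ of the charge. Extended in a line, that growth reaches zero at a ratio of 2.44, which is a reading and lies above the even split. So the end share I read at 83 °C, from scattered readings, is 29.0%. For Friday's run the same line gives a relaxation half-life, read at 83 °C, of 0.748 min, much shorter than the 80 min asked.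

2. Temperature. Sunday's run still shows a share of 78.2% at 25.0 min, while Friday's run, hotter and with more G, is down to 34.6% at 5.00 min. So I put teal and blue near the end share, though one reading cannot show how the ratio shifts with temperature. Red should lead, above an even split, with grey between red and teal; this is kinetic against thermodynamic control.

3. Charge. If L ⇌ Z is first order both ways, the charge of G cancels from the ratio, and the loading of E is 1.1 mol% in each flask, so I expect no effect of either on the end share.

4. The forecast gives red the lead, with red 76%, blue 6%, grey 16% and teal 5%, holding for teal and blue that “L is nearly consumed”. There I part from it: its blue stands below my end share.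

Red leads with 89.4%, against blue 24.3%, grey 42.6% and teal 29.8%.

    L ⇌ Z (K = 1.20, k = 0.160 h⁻¹, Ea = 104 kJ mol⁻¹, ΔH = 15.0 kJ mol⁻¹)
    G ⇌ L (K = 0.770, k = 0.280 h⁻¹, Ea = 91.0 kJ mol⁻¹, ΔH = 17.0 kJ mol⁻¹)
    2 E ⇌ Q (K = 770 L mol⁻¹, k = 640 L mol⁻¹ h⁻¹, Ea = 47.0 kJ mol⁻¹, ΔH = −20.0 kJ mol⁻¹)
    (constants at 35 °C)

The share in Sunday's run at its last reading, without the scatter, is 79.9%; changing the amount of everything leaves 79.9%, red's temperature by itself gives 96.7%, and red's time by itself gives 54.0%. My end share of 29.0% at 83 °C lies between teal's 29.8% at 75 °C and blue's 24.3% at 95 °C, and blue left for 800 min still gives 24.3%.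

(The readings come from a simulation with made-up constants; the scatter is artificial.)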